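The eleven ring carbons are numbered around the perimeter: C1 (ketone), C2, C3 (quaternary CMe), C4, C5 and C6 (ester carbons), C7 (CMe2), C8, C9, C10 (CHMe), C11. Ring A is the cyclobutane C2–C3–C9–C8, ring B the cyclohexanone, ring C the cycloheptane. The route rests on the C2–C3 bond. Because C2 is the α-carbon of the C1 ketone, this bond is formed by a semipinacol 1,2-shift: in a 1-hydroxynorbornane whose bridge carbon C3 is still bonded to C1, an endo triflate at C2 makes C3 migrate from C1 to C2. One operation contracts a cyclopentane to ring A and unveils the ketone. The precursor is a bridged norbornane-1,2-diol made by a ketyl–enone cyclization.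

Key step: step 11

Assumption 1: in step 5 the oxazaborolidinium catalyst is defined as the enantiomer that exposes the Re face of C9 of the bound enone.
Assumption 2: compound 13 may sit partly as its C1–O–C5 hemiketal; the oxygen drives the shift from either form, so it is drawn as the open hydroxy ketone.

Step 1
Reactants: 1 (S)-pantolactone
Product: 2 (2S)-2,4-dihydroxy-N-methoxy-N,3,3-trimethylbutanamide
Conditions: MeNH(OMe)·HCl, i-PrMgCl, THF, −20 → 0 °C
Reagents that add atoms: N,O-dimethylhydroxylamine hydrochloride, CNOC.Cl
Why: Aminolysis of the lactone by MeN(OMe)MgCl gives the N-methoxy-N-methylamide (future C5) without touching the C6 stereocentre and frees the primary C8 hydroxyl.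

Step 2
Reactants: 2 dihydroxy amide
Product: 3 (2S)-2-hydroxy-N-methoxy-N,3,3-trimethyl-4-oxobutanamide
Conditions: TEMPO (10 mol %), PhI(OAc)2, CH2Cl2, rt
Reagents that add atoms: none
Why: Oxoammonium oxidation should be selective for the primary alcohol over the hindered secondary α-hydroxy amide, and the neopentyl aldehyde cannot enolise.

Step 3
Reactants: 3 hydroxy aldehyde
Product: 4 (2S,4E)-2-hydroxy-N-methoxy-N,3,3-trimethyl-6-oxohept-4-enamide
Conditions: Ph3P=CHC(O)Me, toluene, 90 °C
Reagents that add atoms: 1-(triphenyl-λ5-phosphanylidene)propan-2-one, CC(=O)C=P(c1ccccc1)(c1ccccc1)c1ccccc1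
Why: Wittig olefination with the stabilised ylide should give the (E)-enone and brings in C2, C1 and C11.

Step 4
Reactants: 4 hydroxy enone
Product: 5 (2S,4E)-2,6-bis(tert-butyldimethylsilyloxy)-N-methoxy-N,3,3-trimethylhepta-4,6-dienamide
Conditions: TBSOTf (2.4 equiv), Et3N, CH2Cl2, −78 → 0 °C
Reagents that add atoms: tert-butyldimethylsilyl trifluoromethanesulfonate, CC(C)(C)[Si](C)(C)OS(=O)(=O)C(F)(F)F
Why: Silyl triflate and amine protect the C6 hydroxyl and convert the methyl ketone, whose γ-position is quaternary, into the 2-silyloxy diene in one operation.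

Step 5
Reactants: 5 silyloxy diene; 6 (E)-pent-3-en-2-one
Product: 7 Diels–Alder adduct (cyclohexene silyl enol ether with C9 acetyl)
Conditions: 3,3-diphenyl-1-(o-tolyl)tetrahydro-1H,3H-pyrrolo[1,2-c][1,3,2]oxazaborole (20 mol %, the enantiomer that gives 7), Tf2NH (18 mol %), CH2Cl2, −78 → −40 °C
Reagents that add atoms: none
Why: The Diels–Alder cycloaddition builds ring B: the silyloxy group directs C11 to the β-carbon (C10) and C8 to the α-carbon (C9) of the enone, the endo transition state places the C8 side chain cis to the C9 acetyl, the (E)-dienophile places acetyl trans to the C10 methyl, and the chiral Lewis acid selects the enone face, so C8, C9 and C10 are set here.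

Step 6
Reactants: 7 acetyl cyclohexene
Product: 8 isopropenyl cyclohexene
Conditions: Ph3PCH3Br, KN(SiMe3)2, THF, −78 → 0 °C
Reagents that add atoms: methyltriphenylphosphonium bromide, C[P+](c1ccccc1)(c1ccccc1)c1ccccc1.[Br-]
Why: Wittig methylenation at low temperature should turn the acetyl group into the isopropenyl group (C3 with its methyl) without epimerising C9, the amide and silyl enol ether being inert to the ylide.

Step 7
Reactants: 8 N-methoxy-N-methylamide
Product: 9 vinyl ketone
Conditions: CH2=CHMgBr, THF, −20 °C; cold aq NH4Cl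
Reagents that add atoms: vinylmagnesium bromide, C=C[Mg]Br
Why: Addition to the N-methoxy-N-methylamide stops at the chelated tetrahedral intermediate and should give the vinyl ketone, bringing in C4.

Step 8
Reactants: 9 vinyl ketone
Product: 10 cis-fused bicyclic enone with ring B as silyl enol ether
Conditions: second-generation Hoveyda–Grubbs catalyst, RuCl2(H2IMes)(=CH-C6H4-2-OiPr) (5 mol %), toluene, 80 °C
Reagents that add atoms: none
Why: Ring-closing metathesis between the isopropenyl group and the vinyl ketone, held cis on C9 and C8, should close ring C as the C3=C4 enone with loss of ethene.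

Step 9
Reactants: 10 silyl enol ether
Product: 12 C2-hydroxy C1-ketone, via silyloxy epoxide 11 (not isolated)
Conditions: DMDO, acetone/CH2Cl2, −40 °C; then AcOH–THF–H2O, rt
Reagents that add atoms: dimethyldioxirane, CC1(C)OO1
Why: In this Rubottom oxidation the dioxirane should epoxidise the electron-rich enol ether rather than the enone, from the face opposite the cis-fused ring C, and acid hydrolysis of the silyloxy epoxide gives the C2 alcohol trans to the C8 substituent while the hindered C6 silyl ether stays.

Step 10
Reactants: 12 α-hydroxy ketone enone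
Product: 13 bridged keto diol (1-hydroxynorbornane with C1–C3 bond)
Conditions: SmI2 (2.5 equiv), MeOH (4 equiv), THF, −78 °C
Reagents that add atoms: none
Why: Samarium diiodide should reduce the chelated C1 ketone to its ketyl, which adds 5-exo-trig to the enone β-carbon C3 (ketyl–olefin cyclization); the ring system fixes the configuration at C1 and C3, and protonation of the samarium enolate leaves C4 as CH2 beside the C5 ketone.

Step 11
Reactants: 13 bridged keto diol
Product: 15 tricyclic 1,5-diketone 6-O-TBS ether, via endo-C2 triflate 14 (not isolated)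
Conditions: Tf2O (1.1 equiv), 2,6-lutidine (3 equiv), CH2Cl2, −78 → 0 °C
Reagents that add atoms: none
Why: Tf2O should sulfonylate only the secondary endo hydroxyl at C2, and on warming the C2–OTf bond ionises in concert with a 1,2-shift of the bridge carbon C3 from C1 to C2 while the C1 hydroxyl becomes the ketone, lutidine taking the proton. The closest known reaction type is the semipinacol ring contraction of cyclic 2-sulfonyloxy alcohols, here in the sense of a reversed bornyl-to-pinanyl shift. Ring A closes by a suprafacial 1,2-alkyl shift, in effect a backside displacement at C2 by C3, so the cyclopentane C1–C2–C8–C9–C3 contracts to the cyclobutane and the norbornane becomes the bicyclo[3.1.1]heptan-2-one (ring B) spanned by the bicyclo[4.1.1]octane. No new stereocentre arises: C3 migrates with retention and C2 is inverted, its configuration being dictated by the endo oxygen set in step 9. The step needs C3 to move rather than C11 or a hydride; the norbornane secures this because only the C1–C3 bond is antiperiplanar to an endo leaving group, the C8 hydrogen is syn to it (no anti elimination) and a bridgehead epoxide cannot form. Carbonyl formation and loss of triflate should outweigh the added strain and make the closure irreversible, whereas a Michael-type closure of this bond would be reversible and uphill.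

Step 12
Reactants: 15 silyl ether
Product: 16 6-hydroxy 1,5-diketone
Conditions: HF·pyridine, THF, 0 °C → rt
Reagents that add atoms: none
Why: Fluoride cleaves the hindered secondary silyl ether under acidic, non-basic conditions that avoid retro-Michael opening of the strained 1,5-diketone.

Step 13
Reactants: 16 α-hydroxy ketone
Product: 17 5,6-trans-diol 1-ketone
Conditions: Me4NBH(OAc)3, AcOH/MeCN, −30 °C
Reagents that add atoms: none
Why: In this hydroxyl-directed reduction the C6 alkoxyborohydride delivers hydride to C5 from the face of the C6 oxygen, which should give the trans diol and leave the unactivated C1 ketone untouched.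

Step 14
Reactants: 17 diol; 18 angelic acid (two equivalents are incorporated, one per hydroxyl)
Product: 21 target diangelate, via mixed anhydride 19 (not isolated), via 5-O-monoangelate 20 (not isolated)
Conditions: 18 (6 equiv), 2,4,6-trichlorobenzoyl chloride (6 equiv), Et3N (12 equiv), toluene, rt; then 17, 80 °C
Reagents that add atoms: (Z)-2-methylbut-2-enoic acid (second equivalent of 18), C/C=C(/C)C(=O)O
Why: In this Yamaguchi-type acylation, run without a nucleophilic catalyst so that the (Z) geometry of the angelate is kept, each hydroxyl takes one angeloyl group from one molecule of the mixed anhydride, the less hindered C5 hydroxyl first and the neopentyl C6 hydroxyl on prolonged heating with the excess reagent.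

Compound list
1 | (S)-pantolactone, (3S)-3-hydroxy-4,4-dimethyloxolan-2-one | CC1(C)COC(=O)[C@H]1O | starting material
2 | (2S)-2,4-dihydroxy-N-methoxy-N,3,3-trimethylbutanamide | CON(C)C(=O)[C@@H](O)C(C)(C)CO | intermediate
3 | (2S)-2-hydroxy-N-methoxy-N,3,3-trimethyl-4-oxobutanamide | CON(C)C(=O)[C@@H](O)C(C)(C)C=O | intermediate
4 | (2S,4E)-2-hydroxy-N-methoxy-N,3,3-trimethyl-6-oxohept-4-enamide | CON(C)C(=O)[C@@H](O)C(C)(C)/C=C/C(C)=O | intermediate
5 | (2S,4E)-2,6-bis(tert-butyldimethylsilyloxy)-N-methoxy-N,3,3-trimethylhepta-4,6-dienamide | CON(C)C(=O)[C@@H](O[Si](C)(C)C(C)(C)C)C(C)(C)/C=C/C(=C)O[Si](C)(C)C(C)(C)C | intermediate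
6 | (E)-pent-3-en-2-one | C/C=C/C(C)=O | starting material
7 | (2S)-3-[(1R,5R,6S)-6-acetyl-3-(tert-butyldimethylsilyloxy)-5-methylcyclohex-2-en-1-yl]-2-(tert-butyldimethylsilyloxy)-N-methoxy-N,3-dimethylbutanamide; side chain cis to acetyl, acetyl trans to methyl | CC(=O)[C@H]1[C@H](C)CC(O[Si](C)(C)C(C)(C)C)=C[C@H]1C(C)(C)[C@H](O[Si](C)(C)C(C)(C)C)C(=O)N(C)OC | intermediate
8 | analogue of 7 with prop-1-en-2-yl in place of acetyl, same spatial arrangement | C=C(C)[C@H]1[C@H](C)CC(O[Si](C)(C)C(C)(C)C)=C[C@H]1C(C)(C)[C@H](O[Si](C)(C)C(C)(C)C)C(=O)N(C)OC | intermediate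
9 | (4S)-4-(tert-butyldimethylsilyloxy)-5-[3-(tert-butyldimethylsilyloxy)-5-methyl-6-(prop-1-en-2-yl)cyclohex-2-en-1-yl]-5-methylhex-1-en-3-one, ring arrangement as in 8 | C=C(C)[C@H]1[C@H](C)CC(O[Si](C)(C)C(C)(C)C)=C[C@H]1C(C)(C)[C@H](O[Si](C)(C)C(C)(C)C)C(=O)C=C | intermediate
10 | bicyclic enone: ring B as C1=C2 silyl enol ether (1-OTBS), cis-fused at C8/C9 to ring C carrying the C3=C4–C5(=O) enone, 3-methyl, (6S)-OTBS, 7,7-dimethyl; 10-methyl trans to C3 | CC1=CC(=O)[C@@H](O[Si](C)(C)C(C)(C)C)C(C)(C)[C@@H]2C=C(O[Si](C)(C)C(C)(C)C)C[C@@H](C)[C@H]12 | intermediate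
11 | C1–C2 silyloxy epoxide of 10, oxygen on the face opposite ring C | CC1=CC(=O)[C@@H](O[Si](C)(C)C(C)(C)C)C(C)(C)[C@@H]2[C@H]3O[C@@]3(O[Si](C)(C)C(C)(C)C)C[C@@H](C)[C@H]12 | intermediate (not isolated)
12 | bicyclic enone with C1 ketone and C2 hydroxyl trans to the C8 substituent, otherwise as 10 | CC1=CC(=O)[C@@H](O[Si](C)(C)C(C)(C)C)C(C)(C)[C@@H]2[C@@H](O)C(=O)C[C@@H](C)[C@H]12 | intermediate
13 | bridged keto diol: 1-hydroxynorbornane (bridgeheads C1 and C9, bridge C3 bearing methyl and C4, two-carbon bridges C2–C8 and C11–C10) with endo OH at C2 and endo methyl at C10; ring C runs C3–C4–C5(=O)–C6(OTBS)–C7Me2 to exo C8 | C[C@]12CC(=O)[C@@H](O[Si](C)(C)C(C)(C)C)C(C)(C)[C@@H]3[C@@H](O)[C@@]1(O)C[C@@H](C)[C@H]23 | intermediate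
14 | endo-C2 trifluoromethanesulfonate of 13 | C[C@]12CC(=O)[C@@H](O[Si](C)(C)C(C)(C)C)C(C)(C)[C@@H]3[C@@H](OS(=O)(=O)C(F)(F)F)[C@@]1(O)C[C@@H](C)[C@H]23 | intermediate (not isolated)
15 | target skeleton (rings A, B, C) with ketones at C1 and C5 and (6S)-OTBS | O=C1C[C@]2(C)[C@@H]3[C@@H]([C@H]2C(=O)C[C@H]3C)C(C)(C)[C@@H]1O[Si](C)(C)C(C)(C)C | intermediate
16 | target skeleton with ketones at C1 and C5 and free 6-hydroxyl | O=C1C[C@]2(C)[C@@H]3[C@@H]([C@H]2C(=O)C[C@H]3C)C(C)(C)[C@@H]1O | intermediate
17 | target skeleton with C1 ketone and trans-5,6-diol | O[C@H]1C[C@]2(C)[C@@H]3[C@@H]([C@H]2C(=O)C[C@H]3C)C(C)(C)[C@@H]1O | intermediate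
18 | angelic acid, (Z)-2-methylbut-2-enoic acid | C/C=C(/C)C(=O)O | starting material
19 | (Z)-2-methylbut-2-enoic 2,4,6-trichlorobenzoic anhydride | C/C=C(/C)C(=O)OC(=O)c1c(Cl)cc(Cl)cc1Cl | intermediate (not isolated)
20 | 5-O-angeloyl 6-hydroxy tricyclic ketone (monoangelate at the less hindered C5 hydroxyl) | C/C=C(/C)C(=O)O[C@H]1C[C@]2(C)[C@@H]3[C@@H]([C@H]2C(=O)C[C@H]3C)C(C)(C)[C@@H]1O | intermediate (not isolated)
21 | CNP0109825.1, 5,6-di-O-angeloyl tricyclic ketone | C/C=C(/C)C(=O)O[C@H]1C[C@]2(C)[C@@H]3[C@@H]([C@H]2C(=O)C[C@H]3C)C(C)(C)[C@@H]1OC(=O)/C(C)=C\C | target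

Total step count: 14. Longest linear sequence: 14 steps (1 → 21).

Steps most likely to fail

Step 11. The risks are incomplete sulfonylation of the hindered endo C2 hydroxyl, ionisation of the triflate ahead of migration (loss of stereoelectronic control and cationic side reactions), and base-induced retro-Michael opening of the product if the medium turns basic. The fallback separates activation from migration and uses a metal alkoxide as the driving group. From 13, MsCl and Et3N (CH2Cl2, −20 °C) should give the isolable endo-C2 mesylate F1. Et2AlCl (CH2Cl2, −78 → 0 °C) then converts the C1 hydroxyl into an aluminium alkoxide that drives the same C3 shift in a templated, non-ionising way (organoaluminium-promoted pinacol-type rearrangement). The route is rejoined at 15.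

Step 10. The risk is that reductive cleavage of the C2–O or C6–O bond next to the ketones, or plain saturation of the enone, outruns the cyclization. The fallback forms the same C1–C3 bond by a radical chain without a low-valent metal. From 12, Bu3SnH and AIBN (benzene, 80 °C; aqueous KF work-up) generate the O-stannyl ketyl, which should cyclize onto C3. The route is rejoined at 13, and no new compound is made (F0).

Step 5. The risks are poor facial selectivity, because the C6 stereocentre is insulated from the diene by the quaternary C7, inhibition of the catalyst by the amide, and a stepwise Mukaiyama–Michael pathway that erodes the cis C8/C9 relationship. The fallback moves stereocontrol to a covalently bound auxiliary. From 5, cycloaddition with (R)-4-benzyl-3-[(E)-but-2-enoyl]oxazolidin-2-one and Et2AlCl (CH2Cl2, −78 °C) should give the imide F2, the benzyl group shielding the Si face of C9. LiSEt (THF, 0 °C) then cleaves the auxiliary to the thioester F3, and Me2CuLi (Et2O, −40 °C) converts it into the methyl ketone. The route is rejoined at 7.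

Further compounds
F1 | step 11 | endo-C2 methanesulfonate of 13 | C[C@]12CC(=O)[C@@H](O[Si](C)(C)C(C)(C)C)C(C)(C)[C@@H]3[C@@H](OS(C)(=O)=O)[C@@]1(O)C[C@@H](C)[C@H]23
F0 | step 10 | none | none
F2 | step 5 | analogue of 7 with the C9 acyl group as its (R)-4-benzyl-2-oxooxazolidin-3-yl imide | O=C(N1[C@H](Cc2ccccc2)COC1=O)[C@H]1[C@H](C)CC(O[Si](C)(C)C(C)(C)C)=C[C@H]1C(C)(C)[C@H](O[Si](C)(C)C(C)(C)C)C(=O)N(C)OC
F3 | step 5 | analogue of 7 with the C9 acyl group as its S-ethyl thioester | CCSC(=O)[C@H]1[C@H](C)CC(O[Si](C)(C)C(C)(C)C)=C[C@H]1C(C)(C)[C@H](O[Si](C)(C)C(C)(C)C)C(=O)N(C)OC
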